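## Structural features

- The target 23 is an open-chain monoester with one benzene ring (ring A, 4-hydroxy-3,5-dimethoxyphenyl) and no other ring. A five-carbon 3-hydroxy-3-methylglutaric unit (C1–C5) is esterified at C1 by the primary allylic oxygen of (Z)-sinapyl alcohol, and C5 stays a free acid.
- The only stereocentre is C3, a fully substituted carbinol carbon carrying CH3, OH and two CH2–C(=O) arms; no stereocentres are adjacent.
- The two arms differ only four bonds from C3 (O-allyl against O–H). C3 is R only while the two carboxyl termini stay distinguishable, so any symmetrical intermediate (a cyclic anhydride, or an exchange of the ester group between the arms) erases it.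
- Fragile groups:
  - the Z styrenyl double bond, which light, acid or radicals turn into E;
  - the allylic ester para to a phenol, which can ionise, or expel the carboxylate through an extended quinone methide once the phenoxide is formed;
  - the β-hydroxy ester (retro-aldol, dehydration);
  - the electron-rich phenol (oxidation).
- The real difficulty is not the skeleton but making a quaternary carbinol whose two nearly identical arms are different from the start, then unmasking acid and phenol without harming the Z-allylic ester.
- The feature used: C3 with its methyl group, its oxygen and C2–C1(=O) is the β-carbon, β-oxygen, α-carbon and carboxyl of acetoacetic acid. Tied into a six-membered 1,3-dioxin-4-one through a stereogenic acetal carbon, C3 becomes C6 of that ring and can accept the C4–C5 arm as a carbon nucleophile on one face.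

## Logic of the disconnections

**23 back to 21.** The aryl O–Si bond and the O–C bond of the silylethyl ester are the last to be cut. Phenol and C5 acid must be masked while the C1 ester is made, and both masks fall to fluoride. The skeleton is not simplified, but the ester bond can then be formed without competition. The forward step must spare the Z-alkene, the allylic ester and the tertiary carbinol.

**21 back to 15 and 19.** The acyl C1–O(allyl) bond is cut. The ring carbonyl of 15 is already an activated ester, and the acetal that made the stereocentre leaves as 2 in the same operation. This splits the molecule into two fragments of similar size. The alkoxide 20 must attack the ring carbonyl and not the silylethyl ester, since attack on the latter would exchange the arms.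

**15 back to 14, 12 and 10.** These are functional-group changes on the C4–C5 arm: the ester C–O bond, the oxidation level of C5, and the C5–O bond traced back to a terminal alkene. A vinyl group is a CH2CO2H equivalent that is inert to organocopper chemistry and is distinct from the ring carbonyl from the moment it is introduced. The oxidations must be anti-Markovnikov and must not let the new hydroxyl or carboxyl group reach across to the ring carbonyl.

**10 back to 5 and 8.** The C3–C4 bond is cut (C6–vinyl in ring numbering). This is the step that builds the quaternary centre, and it reduces the problem to an acetoacetate derivative with one stereocentre at the acetal carbon. The forward step needs 1,4-addition, attack on one face, and an enolate that does not fragment.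

**5 back to 7, 3, and then 1 and 2.** The C–Br bond, the C5=C6 unsaturation and the two acetal C–O bonds are cut in turn. The stereocentre of 1 sets the acetal carbon in 3 and is then sacrificed, so chirality is stored at C2 until the key step returns it to C6. The forward steps need a cis-selective acetalisation and a dehydrogenation that leaves C2 alone.

**19 back to 18, 17 and 16.** The allylic C–O reduction level, the C=C bond and the aryl O–Si bond are cut. The two side-chain carbons come from a phosphonate reagent, which leads back to a cheap aromatic aldehyde. The olefination must be Z-selective and the geometry must survive the reduction.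

## Other disconnections considered

**Alternative 1:** The cut runs through the C1–C2 bond and the acyl C1–O bond of a four-membered ring. The β-lactone A1 would arise from the enantiopure 2,2-disubstituted epoxide A2 by insertion of CO into its CH2–O bond with [(salph)Al(THF)2][Co(CO)4].
- Mechanism: the aluminium cation activates the epoxide oxygen, Co(CO)4− opens the ring at the unhindered CH2, CO inserts into the new C–Co bond, and the aluminium alkoxide closes onto the acyl cobalt. The C–O bond at the fully substituted carbon is never broken, so A2 passes its configuration on unchanged.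
- In its favour: A1 is a strained acyl donor that 20 should open at the acyl carbon to give 21 directly. Only two steps would separate the key-step product from 23, against five in the chosen plan, and nothing but protecting groups is discarded. On step economy after the key step and on atom economy this alternative is the better one. The stereospecific relay of configuration is at least the equal of an acetal-controlled facial selection.
- Against it: the key step creates no stereocentre. A2 must be obtained enantiopure, and asymmetric epoxidation of a 1,1-disubstituted alkene or a homologation sequence on an epoxy alcohol costs steps or selectivity, so the overall count would probably not fall below that of the chosen plan. β,β-Disubstituted β-lactones are prone to alkyl–oxygen cleavage and loss of CO2, the ester group of A2 can compete for the Lewis acid, and pressurised CO with an air-sensitive cobaltate is needed.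
- Comparison: both plans reach the same tertiary carbinol with two different arms. The chosen plan makes the centre from a cheap hydroxy acid, whereas this one only transmits a centre that has to be secured elsewhere.

**Alternative 2:** The cut is the ring C–O bond of the δ-lactone A3 together with the oxidation level of one of the two hydroxyethyl arms of the achiral triol A4.
- Forward step: horse liver alcohol dehydrogenase with NAD+ recycling would oxidise one enantiotopic CH2OH of A4, the hydroxy aldehyde would close to the six-membered lactol, and a second dehydrogenation would give A3.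
- In its favour: one catalytic step from an achiral triol, in water, with no protecting group and no auxiliary. On step economy up to the stereocentre it is better than the chosen plan, which needs four steps.
- Against it: the enzyme has to tell apart two arms at a carbon whose other substituents, CH3 and OH, are of similar size, so the level of discrimination at a tertiary carbinol is uncertain. The chosen plan rests instead on a bulky tert-butyl group.
- The mapping is also awkward. In A3 as drawn (3S), the lactone carbonyl arm corresponds to the free-acid arm of 23 and the CH2–O terminus to the sinapyl ester carbon. The lactone would have to be opened, C1 masked, C5 oxidised to the acid and esterified with 19, and C1 unmasked: five or more steps, each working against relactonisation.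
- Comparison: the chosen plan meets the same lactonisation tendency once, at 12, so the two are equal in kind on that point. It keeps the ring carbonyl as the acyl donor and avoids the opening and re-differentiation.

**Alternative 3:** The cut is the C2–C3 bond and the acyl C1–O bond. The diazoketone A6, derived from (R)-citramalic acid A7, would lose N2 under PhCO2Ag and Et3N; the fully substituted C3 would migrate to the former diazo carbon with retention, and the ketene would be captured by 19 to give the fully silylated diester A5.
- In its favour: the stereocentre is bought intact in A7 and no stereoselective step is needed at all, which is better than the chosen plan on stereochemical certainty. The ester bond is formed from the neutral alcohol 19 with a ketene as the only acylating species, so exchange of the arms is impossible; in that respect it is better than step 11.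
- Against it: reaching A6 needs differentiation of the two carboxyl groups of A7, silylation of a tertiary hydroxyl, activation of a hindered α-silyloxy acid, and diazomethane or its silyl analogue, with the attendant hazard. The silver-mediated shift of a fully substituted, oxygen-bearing carbon is slow and competes with O–H insertion of the carbenoid into 19. The photochemical variant is ruled out by the Z-styrene.
- Comparison: A5 carries three silyl groups, so the final fluoride step has the same hazards as step 12. The step count (about six to A6, two more to 23) equals that of the chosen plan. The cuprate addition has closer precedent on its substrate class than the Wolff shift has on this one.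

Key step: step 4

Remark on the chemistry: the vinyl cuprate is assumed to enter trans to the tert-butyl group as alkyl cuprates do. With that sense the (S)-acetal 5 leads to (2S,6S)-10 and to R at C3 of 23, so the structures of 5, 10 and 23 are mutually consistent and none needed correcting. The design is tightened by silyl trapping in the key step, a buffered oxidative work-up in step 5 and an acyl-activating esterification in step 7.

## Route

Step 1
Reactants: 1 (S)-3-hydroxybutanoic acid; 2 pivalaldehyde (2,2-dimethylpropanal)
Product: 3 (2S,6S)-2-tert-butyl-6-methyl-1,3-dioxan-4-one (cis)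
Conditions: 2 (2 equiv), TsOH·H2O (cat.), CH2Cl2, reflux, water separator; recrystallisation
Reagents that add atoms: none
Why: Acid-catalysed acetalisation of a β-hydroxy acid with an aldehyde under removal of water; the acetal equilibrates, so the chair with tert-butyl and methyl both equatorial (cis) should predominate, which sets C2 as S from the S centre of 1, and crystallisation removes the trans isomer.

Step 2
Reactants: 3 (2S,6S)-2-tert-butyl-6-methyl-1,3-dioxan-4-one
Product: 7 (S)-5-bromo-2-tert-butyl-6-methyl-4H-1,3-dioxin-4-one, via 6-bromo dioxanone 4 (not isolated), via dioxinone 5 (not isolated), via 5,6-dibromo dioxanone 6 (not isolated)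
Conditions: NBS (2.1 equiv), AIBN (cat.), PhCF3, reflux; then Et3N (1.2 equiv), 0 °C
Reagents that add atoms: N-bromosuccinimide, O=C1CCC(=O)N1Br
Why: Wohl–Ziegler radical bromination at the tertiary, oxygen-activated C6–H gives 4, which loses HBr to the enol ether 5; 5 takes up the bromine released by the second equivalent of NBS to give 6, and base-assisted loss of HBr leaves the vinylic bromide 7; the acetal carbon is untouched and from here on carries the only stereocentre.

Step 3
Reactants: 7 (S)-5-bromo-2-tert-butyl-6-methyl-4H-1,3-dioxin-4-one
Product: 5 (S)-2-tert-butyl-6-methyl-4H-1,3-dioxin-4-one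
Conditions: H2 (1 atm, stopped after 1 equiv), Pd/C (cat.), Et3N (1.1 equiv), EtOAc, 0 °C
Reagents that add atoms: none
Why: Catalytic hydrogenolysis of a vinylic C–Br bond with an amine as HBr acceptor; the C–Br bond should react before the trisubstituted enol-ester double bond, and any over-reduction would only return 3, which can be recycled.

Step 4
Reactants: 5 (S)-2-tert-butyl-6-methyl-4H-1,3-dioxin-4-one; 8 vinylmagnesium bromide
Product: 10 (2S,6S)-2-tert-butyl-6-methyl-6-vinyl-1,3-dioxan-4-one (vinyl trans to tert-butyl), via silyl ketene acetal 9 (not isolated)
Conditions: 8 (3.0 equiv), CuBr·SMe2 (1.5 equiv), THF, −78 → −40 °C; Me3SiCl (3 equiv), then 5, −78 → −40 °C; sat. aq NH4Cl at −40 °C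
Reagents that add atoms: none
Why: Two equivalents of 8 and CuBr·SMe2 give the divinylcuprate, which forms a π-complex with the C5=C6 bond of 5, adds oxidatively at C6 to a trivalent-copper enolate and transfers one vinyl group by reductive elimination, forming the C6–vinyl bond (C3–C4 of 23). Me3SiCl traps the enolate as the silyl ketene acetal 9; this should speed up the slow transfer of an sp2 ligand to a β,β-disubstituted, oxygen-donor-bearing acceptor and suppress β-elimination of the ring oxygen from the metal enolate, and aqueous NH4Cl then hydrolyses 9 to 10. The closest known reaction type is the conjugate addition of dialkylcuprates to enantiopure 2-tert-butyl-6-alkyl-1,3-dioxin-4-ones, of which the vinyl case is a direct extension. No ring is closed. The new stereocentre C6 is controlled by the acetal carbon C2: the dioxinone is a sofa with C2 out of the plane and tert-butyl pseudo-equatorial, and the cuprate enters from the face that carries the axial acetal hydrogen, trans to tert-butyl, which gives 6S. The step needs 1,4- over 1,2-selectivity (secured by the soft cuprate at low temperature), facial selectivity (secured by the acetal) and survival of the ring (secured by silyl trapping and a cold quench).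

Step 5
Reactants: 10 (2S,6S)-2-tert-butyl-6-methyl-6-vinyl-1,3-dioxan-4-one
Product: 12 (2S,6R)-2-tert-butyl-6-(2-hydroxyethyl)-6-methyl-1,3-dioxan-4-one, via alkylborane 11 (not isolated)
Conditions: 9-BBN (1.3 equiv), THF, 0 °C → rt; then pH 7 phosphate buffer, 30% H2O2, 0 °C; crude product used at once
Reagents that add atoms: hydrogen peroxide, OO
Why: Anti-Markovnikov hydroboration of the monosubstituted alkene with the bulky, ester-tolerant 9-BBN puts boron on the terminal carbon (11), and oxidation of the C–B bond with H2O2 at pH 7 avoids an alkoxide, so that the axial hydroxyethyl arm should not transacylate onto the ring carbonyl; C6 is not involved (its descriptor changes to R only through the priority rules).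

Step 6
Reactants: 12 (2S,6R)-2-tert-butyl-6-(2-hydroxyethyl)-6-methyl-1,3-dioxan-4-one
Product: 14 2-[(2S,4R)-2-tert-butyl-4-methyl-6-oxo-1,3-dioxan-4-yl]acetic acid, via aldehyde 13 (not isolated)
Conditions: TEMPO (0.2 equiv), PhI(OAc)2 (2.5 equiv), MeCN/H2O 1:1, 0 °C → rt
Reagents that add atoms: water, O
Why: Oxoammonium (TEMPO) oxidation with PhI(OAc)2 as terminal oxidant takes the primary alcohol through aldehyde 13 and its hydrate to the acid under neutral to weakly acidic conditions that the acylal ring tolerates; no stereocentre is touched.

Step 7
Reactants: 14 2-[(2S,4R)-2-tert-butyl-4-methyl-6-oxo-1,3-dioxan-4-yl]acetic acid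
Product: 15 2-(trimethylsilyl)ethyl 2-[(2S,4R)-2-tert-butyl-4-methyl-6-oxo-1,3-dioxan-4-yl]acetate
Conditions: Me3SiCH2CH2OH (1.5 equiv), DCC (1.2 equiv), DMAP (0.1 equiv), CH2Cl2, 0 °C → rt
Reagents that add atoms: 2-(trimethylsilyl)ethanol, C[Si](C)(C)CCO
Why: Steglich esterification; the carboxyl group is converted at once into an acyl donor and so cannot act as an internal nucleophile toward the ring carbonyl (which would make the two arms equivalent), and the 2-silylethyl ester can later be removed by fluoride without acid or hydrogen.

Step 8
Reactants: 16 syringaldehyde (4-hydroxy-3,5-dimethoxybenzaldehyde)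
Product: 17 4-[(tert-butyldimethylsilyl)oxy]-3,5-dimethoxybenzaldehyde
Conditions: TBSCl (1.3 equiv), imidazole (2.5 equiv), DMF, rt
Reagents that add atoms: tert-butyldimethylsilyl chloride, CC(C)(C)[Si](C)(C)Cl
Why: Silylation of a phenol with a silyl chloride and imidazole; the silyl ether masks the acidic OH during the phosphonate, hydride and alkoxide steps, and the two flanking methoxy groups shield it against later silyl transfer.

Step 9
Reactants: 17 4-[(tert-butyldimethylsilyl)oxy]-3,5-dimethoxybenzaldehyde
Product: 18 methyl (2Z)-3-{4-[(tert-butyldimethylsilyl)oxy]-3,5-dimethoxyphenyl}prop-2-enoate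
Conditions: (CF3CH2O)2P(O)CH2CO2Me (1.2 equiv), KN(SiMe3)2 (1.2 equiv), 18-crown-6 (3 equiv), THF, −78 °C, light excluded
Reagents that add atoms: methyl 2-[bis(2,2,2-trifluoroethoxy)phosphoryl]acetate, COC(=O)CP(=O)(OCC(F)(F)F)OCC(F)(F)F
Why: Still–Gennari variant of the Horner–Wadsworth–Emmons olefination; with the electron-poor phosphonate and a dissociated potassium counter-ion the first adduct should eliminate faster than it equilibrates, so the Z-enoate is the kinetic product, and residual E isomer is removed by chromatography.

Step 10
Reactants: 18 methyl (2Z)-3-{4-[(tert-butyldimethylsilyl)oxy]-3,5-dimethoxyphenyl}prop-2-enoate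
Product: 19 (2Z)-3-{4-[(tert-butyldimethylsilyl)oxy]-3,5-dimethoxyphenyl}prop-2-en-1-ol
Conditions: i-Bu2AlH (2.5 equiv), CH2Cl2, −78 °C; aq potassium sodium tartrate
Reagents that add atoms: none
Why: 1,2-Reduction of a conjugated ester by i-Bu2AlH at low temperature gives the allylic alcohol without touching the alkene geometry or the aryl silyl ether.

Step 11
Reactants: 19 (2Z)-3-{4-[(tert-butyldimethylsilyl)oxy]-3,5-dimethoxyphenyl}prop-2-en-1-ol; 15 2-(trimethylsilyl)ethyl 2-[(2S,4R)-2-tert-butyl-4-methyl-6-oxo-1,3-dioxan-4-yl]acetate
Product: 21 1-[(2Z)-3-{4-[(tert-butyldimethylsilyl)oxy]-3,5-dimethoxyphenyl}prop-2-en-1-yl] 5-[2-(trimethylsilyl)ethyl] (3S)-3-hydroxy-3-methylpentanedioate, via lithium alkoxide 20 (not isolated)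
Conditions: 19, LiN(SiMe3)2 (1.0 equiv), THF, −78 °C; then 15 (1.05 equiv), −78 → −20 °C; AcOH (1.1 equiv), −20 °C
Reagents that add atoms: none
Why: Alkoxide alcoholysis of a 1,3-dioxan-4-one: 20 attacks the ring carbonyl of 15, an acylal-type lactone that is more electrophilic than the alkyl ester and has a hemiacetal oxygen as leaving group, and the opening becomes irreversible through loss of 2; no bond to C3 is broken, so its configuration is kept (the descriptor of 21 is S only because the silylethyl arm outranks the sinapyl arm).

Step 12
Reactants: 21 1-[(2Z)-3-{4-[(tert-butyldimethylsilyl)oxy]-3,5-dimethoxyphenyl}prop-2-en-1-yl] 5-[2-(trimethylsilyl)ethyl] (3S)-3-hydroxy-3-methylpentanedioate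
Product: 23 (3R)-3-hydroxy-5-{[(2Z)-3-(4-hydroxy-3,5-dimethoxyphenyl)prop-2-en-1-yl]oxy}-3-methyl-5-oxopentanoic acid, via phenol silylethyl ester 22 (not isolated)
Conditions: Bu4NF (3 equiv), THF, 0 °C → rt, light excluded; then cold dilute aq HCl to pH 3–4
Reagents that add atoms: none
Why: Fluoride-induced desilylation: the aryl silyl ether is cleaved first (22), then fluoride attacks silicon of the 2-silylethyl ester, which fragments to ethylene, Me3SiF and the carboxylate; no acid, hydrogen or transition metal is used, so the Z-alkene and the allylic ester should survive, and cold acidification gives 23.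

## Compound list

1 | (S)-3-hydroxybutanoic acid | C[C@H](O)CC(=O)O | starting material
2 | pivalaldehyde (2,2-dimethylpropanal) | CC(C)(C)C=O | starting material
3 | (2S,6S)-2-tert-butyl-6-methyl-1,3-dioxan-4-one (cis) | C[C@H]1CC(=O)O[C@@H](C(C)(C)C)O1 | intermediate
4 | (2R)-6-bromo-2-tert-butyl-6-methyl-1,3-dioxan-4-one (C6 epimers, not isolated) | CC1(Br)CC(=O)O[C@@H](C(C)(C)C)O1 | intermediate
5 | (S)-2-tert-butyl-6-methyl-4H-1,3-dioxin-4-one (transient in step 2, isolated in step 3) | CC1=CC(=O)O[C@@H](C(C)(C)C)O1 | intermediate
6 | (2R)-5,6-dibromo-2-tert-butyl-6-methyl-1,3-dioxan-4-one (isomer mixture at C5 and C6, not isolated) | CC1(Br)C(Br)C(=O)O[C@@H](C(C)(C)C)O1 | intermediate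
7 | (S)-5-bromo-2-tert-butyl-6-methyl-4H-1,3-dioxin-4-one | CC1=C(Br)C(=O)O[C@@H](C(C)(C)C)O1 | intermediate
8 | vinylmagnesium bromide | C=C[Mg]Br | starting material
9 | (2S,4R)-2-tert-butyl-4-methyl-6-(trimethylsilyloxy)-4-vinyl-4H-1,3-dioxine (silyl ketene acetal, not isolated) | C=C[C@]1(C)C=C(O[Si](C)(C)C)O[C@@H](C(C)(C)C)O1 | intermediate
10 | (2S,6S)-2-tert-butyl-6-methyl-6-vinyl-1,3-dioxan-4-one (vinyl trans to tert-butyl) | C=C[C@]1(C)CC(=O)O[C@@H](C(C)(C)C)O1 | intermediate
11 | 9-{2-[(2S,4R)-2-tert-butyl-4-methyl-6-oxo-1,3-dioxan-4-yl]ethyl}-9-borabicyclo[3.3.1]nonane (not isolated) | B1(CC[C@]3(C)CC(=O)O[C@@H](C(C)(C)C)O3)C2CCCC1CCC2 | intermediate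
12 | (2S,6R)-2-tert-butyl-6-(2-hydroxyethyl)-6-methyl-1,3-dioxan-4-one | OCC[C@]1(C)CC(=O)O[C@@H](C(C)(C)C)O1 | intermediate
13 | 2-[(2S,4R)-2-tert-butyl-4-methyl-6-oxo-1,3-dioxan-4-yl]acetaldehyde (not isolated) | O=CC[C@]1(C)CC(=O)O[C@@H](C(C)(C)C)O1 | intermediate
14 | 2-[(2S,4R)-2-tert-butyl-4-methyl-6-oxo-1,3-dioxan-4-yl]acetic acid | OC(=O)C[C@]1(C)CC(=O)O[C@@H](C(C)(C)C)O1 | intermediate
15 | 2-(trimethylsilyl)ethyl 2-[(2S,4R)-2-tert-butyl-4-methyl-6-oxo-1,3-dioxan-4-yl]acetate | C[Si](C)(C)CCOC(=O)C[C@]1(C)CC(=O)O[C@@H](C(C)(C)C)O1 | intermediate
16 | syringaldehyde (4-hydroxy-3,5-dimethoxybenzaldehyde) | COc1cc(C=O)cc(OC)c1O | starting material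
17 | 4-[(tert-butyldimethylsilyl)oxy]-3,5-dimethoxybenzaldehyde | COc1cc(C=O)cc(OC)c1O[Si](C)(C)C(C)(C)C | intermediate
18 | methyl (2Z)-3-{4-[(tert-butyldimethylsilyl)oxy]-3,5-dimethoxyphenyl}prop-2-enoate | COC(=O)/C=C\c1cc(OC)c(O[Si](C)(C)C(C)(C)C)c(OC)c1 | intermediate
19 | (2Z)-3-{4-[(tert-butyldimethylsilyl)oxy]-3,5-dimethoxyphenyl}prop-2-en-1-ol | COc1cc(/C=C\CO)cc(OC)c1O[Si](C)(C)C(C)(C)C | intermediate
20 | lithium (2Z)-3-{4-[(tert-butyldimethylsilyl)oxy]-3,5-dimethoxyphenyl}prop-2-en-1-olate (not isolated) | [Li+].[O-]C/C=C\c1cc(OC)c(O[Si](C)(C)C(C)(C)C)c(OC)c1 | intermediate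
21 | 1-[(2Z)-3-{4-[(tert-butyldimethylsilyl)oxy]-3,5-dimethoxyphenyl}prop-2-en-1-yl] 5-[2-(trimethylsilyl)ethyl] (3S)-3-hydroxy-3-methylpentanedioate | COc1cc(/C=C\COC(=O)C[C@](C)(O)CC(=O)OCC[Si](C)(C)C)cc(OC)c1O[Si](C)(C)C(C)(C)C | intermediate
22 | 1-[(2Z)-3-(4-hydroxy-3,5-dimethoxyphenyl)prop-2-en-1-yl] 5-[2-(trimethylsilyl)ethyl] (3S)-3-hydroxy-3-methylpentanedioate (not isolated) | COc1cc(/C=C\COC(=O)C[C@](C)(O)CC(=O)OCC[Si](C)(C)C)cc(OC)c1O | intermediate
23 | (3R)-3-hydroxy-5-{[(2Z)-3-(4-hydroxy-3,5-dimethoxyphenyl)prop-2-en-1-yl]oxy}-3-methyl-5-oxopentanoic acid | COc1cc(/C=C\COC(=O)C[C@](C)(O)CC(=O)O)cc(OC)c1O | target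

## Step count and least certain steps

Total: 12 steps. Longest linear sequence: 9 steps (steps 1–7, 11 and 12); steps 8–10 form the second branch.

**Step 4 (key step).**
- Risk: slow transfer of the vinyl ligand to an electron-rich, β,β-disubstituted acceptor, so that 1,2-attack or fragmentation of the enolate (β-elimination of the ring oxygen on warming) takes over. The small vinyl ligand may also discriminate the two faces less well than alkyl ligands do.
- Fallback, from 5 to 14: the more reactive allylcopper reagent (allylmagnesium bromide, CuBr·SMe2, Me3SiCl, THF, −78 °C) should give (2S,6R)-6-allyl-2-tert-butyl-6-methyl-1,3-dioxan-4-one F1, allyl trans to tert-butyl. Oxidative cleavage of its terminal alkene (RuCl3·xH2O cat., NaIO4, MeCN/EtOAc/H2O) should then give 14 directly. The route is rejoined at 14 and steps 5 and 6 are not needed.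

**Step 5.**
- Risk: transannular acyl transfer. The hydroxyethyl arm sits axial, close to the ring carbonyl, and can attack it with expulsion of the acetal oxygen and loss of 2 during the oxidative work-up or on concentration. The activated carbonyl needed in step 11 would be lost.
- Fallback, from 10 to 14: an aldehyde-selective Wacker oxidation (PdCl2(PhCN)2, CuCl2·2H2O and AgNO2 as catalysts, O2, t-BuOH/MeNO2), of the kind used for alkenes with allylic oxygen, should lead to 13 without a free hydroxyl group ever being present. Pinnick oxidation (NaClO2, NaH2PO4, 2-methylbut-2-ene, t-BuOH/H2O) then gives 14, where the route is rejoined.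

**Step 9.**
- Risk: incomplete Z-selectivity with an electron-rich aryl aldehyde, and Z to E isomerisation of the cinnamate in light. Either would carry the wrong alkene geometry into 23.
- Fallback, from 17 to 19: Corey–Fuchs homologation (CBr4, PPh3, CH2Cl2, 0 °C) to tert-butyl[4-(2,2-dibromoethenyl)-2,6-dimethoxyphenoxy]dimethylsilane F2. Treatment with n-BuLi (2.1 equiv, THF, −78 °C) and paraformaldehyde gives 3-{4-[(tert-butyldimethylsilyl)oxy]-3,5-dimethoxyphenyl}prop-2-yn-1-ol F3. Cis-selective semihydrogenation (H2, Pd/CaCO3 poisoned with Pb(OAc)2, quinoline, EtOAc) gives 19, where the Z geometry is fixed by syn addition of hydrogen.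

**Step 11.**
- Risk: attack of the alkoxide on the silylethyl ester instead of the ring carbonyl, which exchanges the two arms and erodes enantiomeric purity.
- Further risks: deprotonation at the α-carbon followed by β-elimination of the ring oxygen; silyl transfer from the aryl oxygen to the alkoxide; retro-aldol cleavage of the tertiary alkoxide once the ring has opened.
- Fallback, from 15 to 21: hydrolysis of the acetal with a sulfonic acid resin (Dowex 50W, H+ form, MeCN/H2O, 40 °C) to (3S)-3-hydroxy-3-methyl-5-oxo-5-[2-(trimethylsilyl)ethoxy]pentanoic acid F4. Steglich esterification of F4 with the neutral alcohol 19 (EDC·HCl, DMAP cat., CH2Cl2, 0 °C) gives 21. No alkoxide is involved.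

**Step 12.**
- Risk: fluoride frees the phenoxide before the silylethyl ester has fragmented. The phenoxide can push out the allylic carboxylate through an extended quinone methide, and the basic medium can also isomerise the Z-alkene.
- Fallback, from 14 to 23, in which the phenol is unmasked last and under buffered conditions:
  - Esterify 14 with 2,2,2-trichloroethanol (DCC, DMAP cat.) to 2,2,2-trichloroethyl 2-[(2S,4R)-2-tert-butyl-4-methyl-6-oxo-1,3-dioxan-4-yl]acetate F5.
  - Hydrolyse the acetal (Dowex 50W, H+ form, MeCN/H2O) to (3S)-3-hydroxy-3-methyl-5-oxo-5-(2,2,2-trichloroethoxy)pentanoic acid F6.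
  - Steglich esterification with 19 gives the trichloroethyl silyl-protected diester F7.
  - Zn dust in AcOH/THF removes the trichloroethyl group while the phenol is still silylated, giving the silyl-protected acid F8.
  - HF·pyridine buffered with pyridine (THF, 0 °C) cleaves the aryl silyl ether without forming a free phenoxide and gives 23.

## Further compounds

F1 | step 4 | (2S,6R)-6-allyl-2-tert-butyl-6-methyl-1,3-dioxan-4-one | C=CC[C@]1(C)CC(=O)O[C@@H](C(C)(C)C)O1
F0 | step 5 | none | none
F2 | step 9 | tert-butyl[4-(2,2-dibromoethenyl)-2,6-dimethoxyphenoxy]dimethylsilane | COc1cc(C=C(Br)Br)cc(OC)c1O[Si](C)(C)C(C)(C)C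
F3 | step 9 | 3-{4-[(tert-butyldimethylsilyl)oxy]-3,5-dimethoxyphenyl}prop-2-yn-1-ol | COc1cc(C#CCO)cc(OC)c1O[Si](C)(C)C(C)(C)C
F4 | step 11 | (3S)-3-hydroxy-3-methyl-5-oxo-5-[2-(trimethylsilyl)ethoxy]pentanoic acid | OC(=O)C[C@](C)(O)CC(=O)OCC[Si](C)(C)C
F5 | step 12 | 2,2,2-trichloroethyl 2-[(2S,4R)-2-tert-butyl-4-methyl-6-oxo-1,3-dioxan-4-yl]acetate | ClC(Cl)(Cl)COC(=O)C[C@]1(C)CC(=O)O[C@@H](C(C)(C)C)O1
F6 | step 12 | (3S)-3-hydroxy-3-methyl-5-oxo-5-(2,2,2-trichloroethoxy)pentanoic acid | OC(=O)C[C@](C)(O)CC(=O)OCC(Cl)(Cl)Cl
F7 | step 12 | 1-[(2Z)-3-{4-[(tert-butyldimethylsilyl)oxy]-3,5-dimethoxyphenyl}prop-2-en-1-yl] 5-(2,2,2-trichloroethyl) (3S)-3-hydroxy-3-methylpentanedioate | COc1cc(/C=C\COC(=O)C[C@](C)(O)CC(=O)OCC(Cl)(Cl)Cl)cc(OC)c1O[Si](C)(C)C(C)(C)C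
F8 | step 12 | (3R)-5-{[(2Z)-3-{4-[(tert-butyldimethylsilyl)oxy]-3,5-dimethoxyphenyl}prop-2-en-1-yl]oxy}-3-hydroxy-3-methyl-5-oxopentanoic acid | COc1cc(/C=C\COC(=O)C[C@](C)(O)CC(=O)O)cc(OC)c1O[Si](C)(C)C(C)(C)C
A1 | alternative 1 | 2-(trimethylsilyl)ethyl 2-(2-methyl-4-oxooxetan-2-yl)acetate, enantiomer as drawn | O=C1C[C@@](C)(CC(=O)OCC[Si](C)(C)C)O1
A2 | alternative 1 | 2-(trimethylsilyl)ethyl 2-[(2R)-2-methyloxiran-2-yl]acetate | C1[C@@](C)(CC(=O)OCC[Si](C)(C)C)O1
A3 | alternative 2 | (3S)-mevalonolactone, (4S)-4-hydroxy-4-methyloxan-2-one | O=C1C[C@@](C)(O)CCO1
A4 | alternative 2 | 3-methylpentane-1,3,5-triol | CC(O)(CCO)CCO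
A5 | alternative 3 | triethylsilyl ether of 21 (fully silylated diester) | COc1cc(/C=C\COC(=O)C[C@](C)(O[Si](CC)(CC)CC)CC(=O)OCC[Si](C)(C)C)cc(OC)c1O[Si](C)(C)C(C)(C)C
A6 | alternative 3 | 2-(trimethylsilyl)ethyl (3R)-5-diazo-3-methyl-4-oxo-3-[(triethylsilyl)oxy]pentanoate | [N-]=[N+]=CC(=O)[C@](C)(O[Si](CC)(CC)CC)CC(=O)OCC[Si](C)(C)C
A7 | alternative 3 | (R)-citramalic acid, (2R)-2-hydroxy-2-methylbutanedioic acid | O=C(O)[C@](C)(O)CC(=O)O
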